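**Retrosynthetic overview**
- The strategy rests on one feature: ring A carries its phenol oxygen ortho to the chain Cα(H)(CH3)–CβH2–ring C. The array O–C(ring A)–C(ring A)–Cα–Cβ(aryl C) is a ring-opened 2-aryl-3-methyl-2,3-dihydrobenzofuran (O1, C7a, C3a, C3 = Cα, C2 = Cβ).
- Last: global desilylation; before it, the oxolane C2–ring A bond, made by arylzinc attack on the oxocarbenium ion of a 2-sulfonyl oxolane, anti to the cis-3,4-dimethyl pair.
- The oxolane ring is closed early as the γ-lactone 21, from meso-2,3-dimethylsuccinic anhydride by Rh-catalysed arylative desymmetrisation, Felkin–Anh reduction and lactonisation.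
- The ring A/ring C aryl bromide comes from para-bromination of the phenol released by hydrogenolysis of the dihydrobenzofuran C2–O bond, after the ester has been taken down to CH3.
- The temporary dihydrobenzofuran ring is formed first (step 5) and opened in step 9: Rh(II)-carbenoid 1,5-C–H insertion of an aryldiazoacetate into the benzylic C–H of its own O-benzyl ether makes the Cα–Cβ bond.

Key step: step 5

Assumption: Rh2(S-PTTL)4 (step 5) is taken to give the sense of induction drawn; should it give the antipode, the mirror-image catalyst is used and nothing else changes. The Taddol-derived phosphoramidite (step 13) is used as the enantiomer that delivers the drawn configuration.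

**Route**

Step 1
Reactants: 1 4-hydroxybenzaldehyde
Product: 2 4-(triisopropylsilyloxy)benzaldehyde
Conditions: TIPSCl, imidazole, DMF, rt
Reagents that add atoms: chlorotri(propan-2-yl)silane (TIPSCl), CC(C)[Si](Cl)(C(C)C)C(C)C
Why: Standard O-silylation of a phenol, with TIPS chosen because a hindered aryl silyl ether should survive hydride, Rh, Pd/H2 and organometallic steps and still leave with fluoride at the end.

Step 2
Reactants: 2 4-(triisopropylsilyloxy)benzaldehyde
Product: 3 [4-(triisopropylsilyloxy)phenyl]methanol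
Conditions: NaBH4, THF–MeOH, 0 °C
Reagents that add atoms: none
Why: Borohydride reduction of an aromatic aldehyde is fast in the cold and should leave the aryl TIPS ether intact.

Step 3
Reactants: 3 [4-(triisopropylsilyloxy)phenyl]methanol; 4 methyl 2-(2-hydroxyphenyl)acetate
Product: 5 methyl 2-[2-[[4-(triisopropylsilyloxy)phenyl]methoxy]phenyl]acetate
Conditions: PPh3, DIAD, THF, 0 °C → rt
Reagents that add atoms: none
Why: Mitsunobu etherification of a phenol with a primary benzylic alcohol, which avoids the labile 4-silyloxybenzyl halide and the basic conditions under which the hydroxyphenylacetate could lactonise.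

Step 4
Reactants: 5 methyl 2-[2-[[4-(triisopropylsilyloxy)phenyl]methoxy]phenyl]acetate
Product: 6 methyl 2-diazo-2-[2-[[4-(triisopropylsilyloxy)phenyl]methoxy]phenyl]acetate
Conditions: p-ABSA, DBU, MeCN, 0 °C → rt
Reagents that add atoms: 4-acetamidobenzenesulfonyl azide (p-ABSA), CC(=O)Nc1ccc(cc1)S(=O)(=O)N=[N+]=[N-]
Why: Regitz diazo transfer to the DBU-generated arylacetate enolate is the routine entry to aryldiazoacetates and tolerates the ether and silyl groups.

Step 5
Reactants: 6 methyl 2-diazo-2-[2-[[4-(triisopropylsilyloxy)phenyl]methoxy]phenyl]acetate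
Product: 7 methyl (2R,3S)-2-[4-(triisopropylsilyloxy)phenyl]-2,3-dihydro-1-benzofuran-3-carboxylate (cis)
Conditions: Rh2(S-PTTL)4 [dirhodium tetrakis(N-phthaloyl-(S)-tert-leucinate)] (1–2 mol%), toluene, high dilution, −78 °C
Reagents that add atoms: none
Why: The dirhodium carboxylate expels N2 from 6 to give a donor/acceptor rhodium carbenoid at the future Cα, which engages the benzylic ether C–H five atoms away in a concerted, asynchronous three-centre (hydride-transfer-like) insertion. The closest known reaction type is the chiral dirhodium(II) carboxylate-catalysed enantioselective intramolecular C–H insertion of ortho-benzyloxy aryldiazoacetates to cis-2-aryl-2,3-dihydrobenzofuran-3-carboxylates, and this step is that reaction on a silyloxy-substituted substrate. The ring O1–C2–C3–C3a–C7a is closed by 1,5-C–H insertion, forming the C3–C2 bond (Cα–Cβ) with the hydrogen delivered to C3 through a six-membered cyclic array. C3 (S here, the future Cα) is set by the carbenoid face left open by the phthalimido walls of the catalyst, and C2 follows as cis because the aryl group sits away from the catalyst face in the insertion transition state; C2 is erased in step 9, so only C3 has to be right. The step needs chemoselectivity for this one C–H bond over carbene dimerisation, aromatic cycloaddition and ylide formation, which the doubly activated (ether oxygen and p-silyloxyaryl) benzylic position, the selectivity of the donor/acceptor carbenoid, dilution and low temperature should secure. The kinetic cis ester is kept cold and base-free and taken directly into step 6 so that C3 cannot epimerise.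

Step 6
Reactants: 7 methyl (2R,3S)-2-[4-(triisopropylsilyloxy)phenyl]-2,3-dihydro-1-benzofuran-3-carboxylate
Product: 8 [(2R,3R)-2-[4-(triisopropylsilyloxy)phenyl]-2,3-dihydro-1-benzofuran-3-yl]methanol
Conditions: DIBAL-H (3 equiv), CH2Cl2, −78 → −40 °C; Rochelle salt work-up
Reagents that add atoms: none
Why: Ester-to-alcohol reduction with a Lewis acidic, non-basic hydride in the cold removes the enolisable carbonyl before C3 can epimerise; the geometry at C3 is unchanged and only its descriptor changes.

Step 7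
Reactants: 8 [(2R,3R)-2-[4-(triisopropylsilyloxy)phenyl]-2,3-dihydro-1-benzofuran-3-yl]methanol
Product: 9 [(2R,3R)-2-[4-(triisopropylsilyloxy)phenyl]-2,3-dihydro-1-benzofuran-3-yl]methyl 4-methylbenzenesulfonate
Conditions: TsCl, Et3N, DMAP (cat.), CH2Cl2, 0 °C → rt
Reagents that add atoms: 4-methylbenzenesulfonyl chloride (TsCl), Cc1ccc(cc1)S(Cl)(=O)=O
Why: Sulfonylation of an unhindered primary alcohol activates the oxygen for hydride displacement without touching either stereocentre.

Step 8
Reactants: 9 [(2R,3R)-2-[4-(triisopropylsilyloxy)phenyl]-2,3-dihydro-1-benzofuran-3-yl]methyl 4-methylbenzenesulfonate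
Product: 10 (2R,3S)-3-methyl-2-[4-(triisopropylsilyloxy)phenyl]-2,3-dihydro-1-benzofuran (cis)
Conditions: LiBHEt3, THF, 0 °C → rt
Reagents that add atoms: none
Why: SN2 hydride displacement of a primary tosylate by the strongly nucleophilic, weakly basic triethylborohydride should outrun elimination to the exocyclic alkene and gives the Cα methyl group.

Step 9
Reactants: 10 (2R,3S)-3-methyl-2-[4-(triisopropylsilyloxy)phenyl]-2,3-dihydro-1-benzofuran
Product: 11 2-[(2R)-1-[4-(triisopropylsilyloxy)phenyl]propan-2-yl]phenol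
Conditions: H2 (4 bar), 10% Pd/C, EtOAc–AcOH, rt
Reagents that add atoms: none
Why: Catalytic hydrogenolysis of the benzylic C2–O bond of a benzyl aryl ether (the same ring opening that converts pterocarpans into isoflavans) should cleave only that bond, turning C2 into CβH2 and freeing the ring A phenol, while C3 carries no C–O bond and stays as (R)-Cα.

Step 10
Reactants: 11 2-[(2R)-1-[4-(triisopropylsilyloxy)phenyl]propan-2-yl]phenol
Product: 12 4-bromo-2-[(2R)-1-[4-(triisopropylsilyloxy)phenyl]propan-2-yl]phenol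
Conditions: NBS (1.0 equiv), MeCN, −20 → 0 °C, dark
Reagents that add atoms: N-bromosuccinimide, O=C1CCC(=O)N1Br
Why: Electrophilic aromatic bromination in a polar solvent without amine should go para to the free phenol, whose ring is far more activated than the silyl ether ring C.

Step 11
Reactants: 12 4-bromo-2-[(2R)-1-[4-(triisopropylsilyloxy)phenyl]propan-2-yl]phenol
Product: 13 [4-bromo-2-[(2R)-1-[4-(triisopropylsilyloxy)phenyl]propan-2-yl]phenoxy]tri(propan-2-yl)silane
Conditions: TIPSOTf, 2,6-lutidine, CH2Cl2, 0 °C → rt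
Reagents that add atoms: triisopropylsilyl trifluoromethanesulfonate (TIPSOTf), CC(C)[Si](OS(=O)(=O)C(F)(F)F)(C(C)C)C(C)C
Why: Silyl triflate silylation overcomes the hindrance of the ortho sec-alkyl group and masks the acidic phenol before metalation.

Step 12
Reactants: 14 meso-2,3-dimethylsuccinic acid
Product: 15 (3R,4S)-3,4-dimethyloxolane-2,5-dione (cis-2,3-dimethylsuccinic anhydride, meso)
Conditions: AcCl, reflux; evaporate
Reagents that add atoms: none
Why: Dehydrative cyclisation of a 1,4-diacid with acetyl chloride gives the cyclic anhydride, and the meso acid gives the cis (meso) isomer.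

Step 13
Reactants: 16 (4-bromophenoxy)tri(propan-2-yl)silane; 15 (3R,4S)-3,4-dimethyloxolane-2,5-dione
Product: 19 (2R,3S)-2,3-dimethyl-4-oxo-4-[4-(triisopropylsilyloxy)phenyl]butanoic acid, via aryllithium 17 (not isolated), via arylzinc triflate 18 (not isolated)
Conditions: n-BuLi, THF, −78 °C; Zn(OTf)2, −78 °C → rt; then 15, [Rh(cod)Cl]2 (4 mol%), Taddol-PNMe2 phosphoramidite (8 mol%, enantiomer chosen for the (2R,3S) product), THF, 50 °C; aq. HCl work-up
Reagents that add atoms: none
Why: Rhodium/phosphoramidite-catalysed enantioselective arylative desymmetrisation of a meso succinic anhydride with an in situ arylzinc acylates one enantiotopic carbonyl only, so the anti-dimethyl keto acid is formed with both methyl-bearing centres fixed by the ligand and without epimerisation α to the ketone.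

Step 14
Reactants: 19 (2R,3S)-2,3-dimethyl-4-oxo-4-[4-(triisopropylsilyloxy)phenyl]butanoic acid
Product: 21 (3R,4S,5S)-3,4-dimethyl-5-[4-(triisopropylsilyloxy)phenyl]oxolan-2-one, via hydroxy acid 20 (not isolated)
Conditions: L-Selectride (2.5 equiv), THF, −78 °C; 2 M HCl; p-TsOH (cat.), CH2Cl2, rt
Reagents that add atoms: none
Why: Felkin–Anh reduction of the α-methyl aryl ketone by a bulky hydride (large group CH(CH3)CO2Li anti to the hydride) gives the (4S) carbinol, and acid lactonisation then closes the oxolane ring as the 3,4-cis-4,5-trans lactone, which is also the more stable C5 epimer should the electron-rich benzylic centre equilibrate in acid.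

Step 15
Reactants: 21 (3R,4S,5S)-3,4-dimethyl-5-[4-(triisopropylsilyloxy)phenyl]oxolan-2-one
Product: 22 (3R,4S,5S)-3,4-dimethyl-5-[4-(triisopropylsilyloxy)phenyl]oxolan-2-ol (anomeric mixture)
Conditions: DIBAL-H (1.1 equiv), CH2Cl2, −78 °C; Rochelle salt work-up
Reagents that add atoms: none
Why: Partial reduction of a γ-lactone stops at the lactol because the tetrahedral aluminium alkoxide is stable at −78 °C, and the non-basic conditions leave the epimerisable C3 methyl centre alone.

Step 16
Reactants: 22 (3R,4S,5S)-3,4-dimethyl-5-[4-(triisopropylsilyloxy)phenyl]oxolan-2-ol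
Product: 23 (3R,4S,5S)-2-(benzenesulfonyl)-3,4-dimethyl-5-[4-(triisopropylsilyloxy)phenyl]oxolane (anomeric mixture)
Conditions: PhSO2H, CaCl2, CH2Cl2, rt
Reagents that add atoms: benzenesulfinic acid, OS(=O)c1ccccc1
Why: Acid-mediated anomeric substitution of a lactol by sulfinate through the oxocarbenium ion gives a storable 2-sulfonyl cyclic ether that re-ionises readily with zinc and magnesium salts.

Step 17
Reactants: 13 [4-bromo-2-[(2R)-1-[4-(triisopropylsilyloxy)phenyl]propan-2-yl]phenoxy]tri(propan-2-yl)silane; 23 (3R,4S,5S)-2-(benzenesulfonyl)-3,4-dimethyl-5-[4-(triisopropylsilyloxy)phenyl]oxolane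
Product: 26 (2R,3R,4S,5S)-3,4-dimethyl-5-[4-(triisopropylsilyloxy)phenyl]-2-[4-(triisopropylsilyloxy)-3-[(2R)-1-[4-(triisopropylsilyloxy)phenyl]propan-2-yl]phenyl]oxolane, via arylmagnesium bromide 24 (not isolated), via arylzinc bromide 25 (not isolated)
Conditions: 13, Mg turnings (I2 activation), THF, 50 °C; ZnBr2, THF, 0 °C → rt; then 23, THF, rt
Reagents that add atoms: none
Why: Substitution of a 2-sulfonyl cyclic ether by an arylzinc reagent proceeds through the five-membered oxocarbenium ion, and both sterics and the inside-attack model place the aryl group on the face anti to the cis-3,4-dimethyl pair, which sets C2 as R (2,3-trans, 2,5-cis); a stereoisomer arising from a minor enantiomer of either fragment would be a diastereomer and could be removed here.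

Step 18
Reactants: 26 (2R,3R,4S,5S)-tris(triisopropylsilyl) ether
Product: 27 4-[(2S,3S,4R,5R)-5-[4-hydroxy-3-[(2R)-1-(4-hydroxyphenyl)propan-2-yl]phenyl]-3,4-dimethyloxolan-2-yl]phenol (CNP0232576.1)
Conditions: TBAF (3.3 equiv), AcOH (3.3 equiv), THF, 0 °C → rt
Reagents that add atoms: none
Why: Fluoride-induced cleavage of the three aryl silyl ethers, buffered with acetic acid so that the electron-rich phenolates are not exposed to base or air, touches no stereocentre.

**Compound list**
1 | 4-hydroxybenzaldehyde | O=Cc1ccc(O)cc1 | starting material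
2 | 4-(triisopropylsilyloxy)benzaldehyde | O=Cc1ccc(O[Si](C(C)C)(C(C)C)C(C)C)cc1 | intermediate
3 | [4-(triisopropylsilyloxy)phenyl]methanol | OCc1ccc(O[Si](C(C)C)(C(C)C)C(C)C)cc1 | intermediate
4 | methyl 2-(2-hydroxyphenyl)acetate | COC(=O)Cc1ccccc1O | starting material
5 | methyl 2-[2-[[4-(triisopropylsilyloxy)phenyl]methoxy]phenyl]acetate | COC(=O)Cc1ccccc1OCc1ccc(O[Si](C(C)C)(C(C)C)C(C)C)cc1 | intermediate
6 | methyl 2-diazo-2-[2-[[4-(triisopropylsilyloxy)phenyl]methoxy]phenyl]acetate | COC(=O)C(=[N+]=[N-])c1ccccc1OCc1ccc(O[Si](C(C)C)(C(C)C)C(C)C)cc1 | intermediate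
7 | methyl (2R,3S)-2-[4-(triisopropylsilyloxy)phenyl]-2,3-dihydro-1-benzofuran-3-carboxylate | c1ccc2c(c1)[C@H](C(=O)OC)[C@H](c1ccc(O[Si](C(C)C)(C(C)C)C(C)C)cc1)O2 | intermediate
8 | [(2R,3R)-2-[4-(triisopropylsilyloxy)phenyl]-2,3-dihydro-1-benzofuran-3-yl]methanol | c1ccc2c(c1)[C@H](CO)[C@H](c1ccc(O[Si](C(C)C)(C(C)C)C(C)C)cc1)O2 | intermediate
9 | [(2R,3R)-2-[4-(triisopropylsilyloxy)phenyl]-2,3-dihydro-1-benzofuran-3-yl]methyl 4-methylbenzenesulfonate | c1ccc2c(c1)[C@H](COS(=O)(=O)c1ccc(C)cc1)[C@H](c1ccc(O[Si](C(C)C)(C(C)C)C(C)C)cc1)O2 | intermediate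
10 | (2R,3S)-3-methyl-2-[4-(triisopropylsilyloxy)phenyl]-2,3-dihydro-1-benzofuran | c1ccc2c(c1)[C@H](C)[C@H](c1ccc(O[Si](C(C)C)(C(C)C)C(C)C)cc1)O2 | intermediate
11 | 2-[(2R)-1-[4-(triisopropylsilyloxy)phenyl]propan-2-yl]phenol | Oc1ccccc1[C@H](C)Cc1ccc(O[Si](C(C)C)(C(C)C)C(C)C)cc1 | intermediate
12 | 4-bromo-2-[(2R)-1-[4-(triisopropylsilyloxy)phenyl]propan-2-yl]phenol | Oc1ccc(Br)cc1[C@H](C)Cc1ccc(O[Si](C(C)C)(C(C)C)C(C)C)cc1 | intermediate
13 | [4-bromo-2-[(2R)-1-[4-(triisopropylsilyloxy)phenyl]propan-2-yl]phenoxy]tri(propan-2-yl)silane | CC(C)[Si](C(C)C)(C(C)C)Oc1ccc(Br)cc1[C@H](C)Cc1ccc(O[Si](C(C)C)(C(C)C)C(C)C)cc1 | intermediate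
14 | meso-2,3-dimethylsuccinic acid | C[C@H](C(=O)O)[C@@H](C)C(=O)O | starting material
15 | (3R,4S)-3,4-dimethyloxolane-2,5-dione | C[C@@H]1[C@H](C)C(=O)OC1=O | intermediate
16 | (4-bromophenoxy)tri(propan-2-yl)silane | Brc1ccc(O[Si](C(C)C)(C(C)C)C(C)C)cc1 | starting material
17 | [4-(triisopropylsilyloxy)phenyl]lithium | [Li]c1ccc(O[Si](C(C)C)(C(C)C)C(C)C)cc1 | intermediate
18 | [4-(triisopropylsilyloxy)phenyl]zinc trifluoromethanesulfonate | FC(F)(F)S(=O)(=O)O[Zn]c1ccc(O[Si](C(C)C)(C(C)C)C(C)C)cc1 | intermediate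
19 | (2R,3S)-2,3-dimethyl-4-oxo-4-[4-(triisopropylsilyloxy)phenyl]butanoic acid | C[C@@H](C(=O)O)[C@H](C)C(=O)c1ccc(O[Si](C(C)C)(C(C)C)C(C)C)cc1 | intermediate
20 | (2R,3S,4S)-4-hydroxy-2,3-dimethyl-4-[4-(triisopropylsilyloxy)phenyl]butanoic acid | C[C@@H](C(=O)O)[C@H](C)[C@H](O)c1ccc(O[Si](C(C)C)(C(C)C)C(C)C)cc1 | intermediate
21 | (3R,4S,5S)-3,4-dimethyl-5-[4-(triisopropylsilyloxy)phenyl]oxolan-2-one | C[C@@H]1[C@H](C)[C@@H](c2ccc(O[Si](C(C)C)(C(C)C)C(C)C)cc2)OC1=O | intermediate
22 | (3R,4S,5S)-3,4-dimethyl-5-[4-(triisopropylsilyloxy)phenyl]oxolan-2-ol | C[C@@H]1[C@H](C)[C@@H](c2ccc(O[Si](C(C)C)(C(C)C)C(C)C)cc2)OC1O | intermediate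
23 | (3R,4S,5S)-2-(benzenesulfonyl)-3,4-dimethyl-5-[4-(triisopropylsilyloxy)phenyl]oxolane | C[C@@H]1[C@H](C)[C@@H](c2ccc(O[Si](C(C)C)(C(C)C)C(C)C)cc2)OC1S(=O)(=O)c1ccccc1 | intermediate
24 | [4-(triisopropylsilyloxy)-3-[(2R)-1-[4-(triisopropylsilyloxy)phenyl]propan-2-yl]phenyl]magnesium bromide | Br[Mg]c1ccc(O[Si](C(C)C)(C(C)C)C(C)C)c(c1)[C@H](C)Cc1ccc(O[Si](C(C)C)(C(C)C)C(C)C)cc1 | intermediate
25 | [4-(triisopropylsilyloxy)-3-[(2R)-1-[4-(triisopropylsilyloxy)phenyl]propan-2-yl]phenyl]zinc bromide | Br[Zn]c1ccc(O[Si](C(C)C)(C(C)C)C(C)C)c(c1)[C@H](C)Cc1ccc(O[Si](C(C)C)(C(C)C)C(C)C)cc1 | intermediate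
26 | (2R,3R,4S,5S)-3,4-dimethyl-5-[4-(triisopropylsilyloxy)phenyl]-2-[4-(triisopropylsilyloxy)-3-[(2R)-1-[4-(triisopropylsilyloxy)phenyl]propan-2-yl]phenyl]oxolane | C[C@@H]1[C@H](C)[C@@H](c2ccc(O[Si](C(C)C)(C(C)C)C(C)C)cc2)O[C@H]1c1ccc(O[Si](C(C)C)(C(C)C)C(C)C)c([C@H](C)Cc2ccc(O[Si](C(C)C)(C(C)C)C(C)C)cc2)c1 | intermediate
27 | 4-[(2S,3S,4R,5R)-5-[4-hydroxy-3-[(2R)-1-(4-hydroxyphenyl)propan-2-yl]phenyl]-3,4-dimethyloxolan-2-yl]phenol | C[C@@H]1[C@H](C)[C@@H](c2ccc(O)cc2)O[C@H]1c1ccc(O)c([C@H](C)Cc2ccc(O)cc2)c1 | target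

**Totals**
Total step count: 18.
Longest linear sequence: 13 steps (steps 1–11, 17, 18); the oxolane branch is steps 12–16.

**Steps most likely to fail**

Step 5. What may go wrong is insufficient enantioface discrimination at the carbenoid carbon, or erosion of the kinetic cis ester by epimerisation at C3 before reduction.

Step 17. What may go wrong is poor facial selectivity in the aryl transfer to the oxocarbenium ion, sluggish ionisation of the sulfone, or loss of the C3 configuration through proton loss to the enol ether. The fallback introduces the aryl group at the lactone oxidation level and makes the C2–H bond last. It sets out from bromide 13 and lactone 21. Bromine–lithium exchange on 13 (n-BuLi, THF, −78 °C) and addition to 21 should give the cyclic hemiketal (3R,4S,5S)-2-aryl-3,4-dimethyl-5-[4-(triisopropylsilyloxy)phenyl]oxolan-2-ol F1. Et3SiH/BF3·OEt2 (CH2Cl2, −78 → −20 °C) reduces the 2-aryl oxocarbenium ion. The Lewis acid is then left to equilibrate the benzylic C2 centre, through the ring-opened benzylic cation, to the thermodynamically preferred 2,3-trans arrangement. The route is rejoined at 26.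

Step 13. What may go wrong is low enantioselectivity or conversion in the rhodium-catalysed aryl transfer with the silyloxy-substituted arylzinc, or epimerisation α to the new ketone. The fallback desymmetrises by alcoholysis and forms the ketone by acylation. It sets out from anhydride 15. Cinchona-alkaloid-mediated methanolysis (quinidine or quinine, whichever gives the required half-ester; MeOH, toluene, −55 °C) should give (2S,3R)-4-methoxy-2,3-dimethyl-4-oxobutanoic acid F2. EtSH/DCC/DMAP should give the thioester methyl (2R,3S)-4-(ethylsulfanyl)-2,3-dimethyl-4-oxobutanoate F3. Palladium-catalysed Fukuyama coupling with the arylzinc made from 16 should give the keto ester methyl (2R,3S)-2,3-dimethyl-4-oxo-4-[4-(triisopropylsilyloxy)phenyl]butanoate F4. L-Selectride reduction followed by p-TsOH closes the lactone with loss of methanol, and the route is rejoined at 21.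

Further compounds
F1 | step 17 | (3R,4S,5S)-3,4-dimethyl-5-[4-(triisopropylsilyloxy)phenyl]-2-[4-(triisopropylsilyloxy)-3-[(2R)-1-[4-(triisopropylsilyloxy)phenyl]propan-2-yl]phenyl]oxolan-2-ol | C[C@@H]1[C@H](C)[C@@H](c2ccc(O[Si](C(C)C)(C(C)C)C(C)C)cc2)OC1(O)c1ccc(O[Si](C(C)C)(C(C)C)C(C)C)c([C@H](C)Cc2ccc(O[Si](C(C)C)(C(C)C)C(C)C)cc2)c1
F2 | step 13 | (2S,3R)-4-methoxy-2,3-dimethyl-4-oxobutanoic acid | C[C@@H](C(=O)OC)[C@H](C)C(=O)O
F3 | step 13 | methyl (2R,3S)-4-(ethylsulfanyl)-2,3-dimethyl-4-oxobutanoate | C[C@@H](C(=O)OC)[C@H](C)C(=O)SCC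
F4 | step 13 | methyl (2R,3S)-2,3-dimethyl-4-oxo-4-[4-(triisopropylsilyloxy)phenyl]butanoate | C[C@@H](C(=O)OC)[C@H](C)C(=O)c1ccc(O[Si](C(C)C)(C(C)C)C(C)C)cc1
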